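The closed, stirred vessel holds L in the first phase and Q in the second; Q crosses over as E, which turns L into X and may also attack X or decay to J.

common to all: L 24 mM
- east: Q 36 mM; the very flask that is asked about, followed so far
- south-west: Q 24 mM; run made earlier
- flask: Q 36.0 mM; time 15 min; volume of the second phase over the first 0.50

- east (time / min: X / %): 1.00: 0.3; 2.00: 4.7; 3.00: 7.3; 4.00: 10.4; 5.00: 12.2; 6.00: 14.4; 8.00: 17.2
- south-west (time / min: X / %): 1.33: 2.5; 2.00: 3.2; 3.00: 5.5; 4.00: 6.8; 6.00: 10.0; 10.0: 15.0; 15.0: 18.9

(each reading ± 0.5 percentage points)

1. the X standing at 15 min, as a percentage of the L charged
2. the change that raises the amount of X at 15 min, in percent of the L charged most ("none" if none brings more than 2 percentage points) (alpha / eta / none)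
3. amount of X at 15 min, in percent of the L charged, after eta

- alpha: doubling the transfer coefficient of Q, all else as stated
- eta: doubling the amount of Q, all else as stated

- in the second phase: Q; everything else is in the first
- charges count per volume of the first phase; a concentration in a rate is the amount of a species over the volume of its own phase; every rate counts per litre of the first phase
- what was read earlier has a scatter of 0.5 percentage points, one standard deviation
- candidate steps: E <-> Q; L + E -> X; E + X -> D; E -> J
- the earlier runs hold the two phases in the same ratio of volumes as the flask asked about

In the south-west run the slope of X falls to half between the stretch from 3.00 min to 6.00 min and the stretch from 10.0 min to 15.0 min, while X reaches 18.9% of the L charged. L is not constant over that stretch, so no single species is credited with this decline; the decline as a whole, whatever its causes, is read from these scattered readings as the fading constant κ, the fraction of the X rate lost per minute, and κ is what is held constant: 0.0817 min⁻¹. The X still to come is then the present slope over κ. Taken over to the east flask, the last two readings give a reserve of 15.8% beyond 8.00 min. Part of it arrives by 15 min, so this reckoning commits to 24.1%.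

The forecast, holding that “Doubling Q roughly doubles the driving force”, gives 25%, which is higher than this reckoning, chooses eta and puts X after it at 41%.

    E ⇌ Q, rate k1*([E] - [Q]/K1) per volume of the first phase (partition coefficient = 1.50, kL = 0.861 min⁻¹)
    L + E → X (k = 1.66 M⁻¹ min⁻¹)
    E + X → D (k = 1.88 M⁻¹ min⁻¹)
    E → J (k = 0.0269 min⁻¹)

The east flask stands at 25.2% after 15 min; eta is the best change, reaching 33.8%, a gain of 8.6 percentage points, more than the 0.27 points of alpha. At that time X is made 2.41 times faster than it is used up. With κ, the reserve remaining at 15 min is 8.9 points, which on top of 25.2% makes 34.1%; the same flask left for 150 min holds 34.5% of X.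

The numbers in the tables were generated by integration for substances that don't exist, and the scatter is random.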